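## Retrosynthetic overview

1. Target ⇐ Me2CuLi conjugate addition to a 15-nor-enone triester; this installs C15 and sets C3 last.
2. Ester triad ⇐ C7 angeloylation, C8 acetylation, OH-directed C8 reduction, Rubottom C7–O, and the key catalyst-controlled C9–O bond (α-angeloyloxylation of a 1,8-dione).
3. 1,8-Dione ⇐ C8–H ketonisation of 15-norlongipin-2-en-1-one ⇐ decarbonylation, SeO2 and allylic oxidation of (+)-α-longipinene.
4. No ring is formed: the cyclobutane, six- and seven-membered rings are carried intact from (+)-α-longipinene, and all strategic bonds made are C–O bonds.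

**Target:** (3R,4S,5S,7S,8R,9S,10R,11R)-8α-acetoxy-7β,9α-bis(angeloyloxy)longipinan-1-one (angeloyl = (Z)-2-methylbut-2-enoyl).

**Numbering (longipinane):** ring C1–C2–…–C11–C1 with extra bonds C4–C10 and C5–C11 (cyclobutane C4–C5–C11–C10). C12/C13 sit on C6, C14 on C10, C15 on C3. On the seven-membered ring, α is the face toward C11 and β the face toward C4.

**Assumption 1:** commercial (+)-α-longipinene is the (1R,2S,7R,8R) enantiomer, whose cage (C4, C5, C10, C11) already has the absolute configuration of the target.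

**Assumption 2:** 9-amino(9-deoxy)epi-quinine is the pseudoenantiomer that delivers the acyloxy group to the α face (9S); if a test run shows the opposite sense, the quinidine-derived amine is used instead.

## Route

Step 1
Reactants: 1 (+)-α-longipinene
Product: 2 (4R,5S,10R,11R)-longipin-2-en-1-one
Conditions: CrO3, 3,5-dimethylpyrazole, CH2Cl2, −20 °C
Reagents that add atoms: chromium trioxide, O=[Cr](=O)=O
Why: Allylic C–H oxidation (CrO3·3,5-dimethylpyrazole) converts the ring allylic methylene C1 into the enone, as in α-pinene → verbenone; C4 is a bridgehead and no stereocentre is touched.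

Step 2
Reactants: 2 (4R,5S,10R,11R)-longipin-2-en-1-one
Product: 4 (4S,5S,10R,11R)-1-oxolongipin-2-en-15-al, via 15-hydroxy enone 3 (not isolated)
Conditions: SeO2, 1,4-dioxane/H2O, 90 °C
Reagents that add atoms: selenium dioxide, O=[Se]=O
Why: Riley-type SeO2 oxidation of the γ-methyl of a β-methyl enone gives the allylic alcohol and then the aldehyde; the bridgehead C11 cannot enolise, so no other position is activated.

Step 3
Reactants: 4 (4S,5S,10R,11R)-1-oxolongipin-2-en-15-al
Product: 5 (4S,5S,10R,11R)-15-norlongipin-2-en-1-one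
Conditions: [Rh(dppp)2]Cl (5 mol%), xylenes, 140 °C, N2 sweep
Reagents that add atoms: none
Why: Rh-catalysed (Tsuji–Wilkinson type) decarbonylation of the enal excises C15 and leaves an enone with no enolisable hydrogen, which masks the C1 ketone for steps 6–10 and is the acceptor for the final methyl delivery.

Step 4
Reactants: 5 (4S,5S,10R,11R)-15-norlongipin-2-en-1-one
Product: 6 (4S,5S,10R,11R)-15-norlongipin-2-ene-1,8-dione
Conditions: quinuclidine, Me4NBF4, HFIP, MeCN, O2, RVC(+)/Ni(−), constant current, rt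
Reagents that add atoms: dioxygen, O=O
Why: Quinuclidine-mediated electrochemical C–H oxidation: the electrophilic aminium radical abstracts H from the most hydridic, least hindered methylene, C8 (a CH2 flanked by two CH2–Cq units, the same motif as C2 of sclareolide); cyclobutane, α-carbonyl and neopentyl C–H bonds are disfavoured, and O2 trapping leads to the ketone.

Step 5
Reactants: 7 angelic acid (2 equiv)
Product: 9 di(angeloyl) peroxide, via peroxyangelic acid 8 (not isolated)
Conditions: H2O2 (50% aq., 0.5 equiv), DCC (1.0 equiv), CH2Cl2/Et2O, 0 °C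
Reagents that add atoms: hydrogen peroxide, OO; angelic acid (the second equivalent of 7), C/C=C(/C)C(=O)O
Why: Carbodiimide coupling of two molecules of the acid with one H2O2 (first acylation to the peracid 8, then acylation of 8 by a second DCC-activated molecule of 7) gives the symmetrical diacyl peroxide without an acid chloride, so the (Z)-alkene does not isomerise, and at 0 °C the electron-poor alkene is not epoxidised by 8.

Step 6
Reactants: 6 (4S,5S,10R,11R)-15-norlongipin-2-ene-1,8-dione; 9 di(angeloyl) peroxide (1.05 equiv)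
Product: 10 (4S,5S,9S,10R,11R)-9-angeloyloxy-15-norlongipin-2-ene-1,8-dione
Conditions: 9-amino(9-deoxy)epi-quinine (20 mol%), Cl3CCO2H (40 mol%), BHT (10 mol%), THF, 25 °C, dark
Reagents that add atoms: none
Why: Proposed new method: primary-amine enamine catalysis with a di(alkenoyl) peroxide as electrophilic oxygen source, in which the enamine of the C8 ketone forms toward C9 (C7 is flanked on both faces by the C6 gem-dimethyl group, whereas the C10 substituents are tied back in the cyclobutane; the enone cannot enolise) and its β-carbon attacks the O–O σ* of 9, held by hydrogen bonding to the protonated quinuclidine, in an SN2-type acyloxy transfer that forms the C9–O bond with the angelate already in place; because the C8=C9 enamine lies on the local mirror plane of the cage, the catalyst alone chooses the face and gives 9α (9S); the closest known reaction is the amine-catalysed asymmetric α-benzoyloxylation of cyclic ketones with dibenzoyl peroxide.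

Step 7
Reactants: 10 (4S,5S,9S,10R,11R)-9-angeloyloxy-15-norlongipin-2-ene-1,8-dione
Product: 13 (4S,5S,7S,9S,10R,11R)-9-angeloyloxy-7-hydroxy-15-norlongipin-2-ene-1,8-dione, via TMS enol ether 11 (not isolated), via silyloxy epoxide 12 (not isolated)
Conditions: TMSOTf, Et3N, CH2Cl2, −20 °C; then DMDO, acetone, −40 °C; then AcOH, THF/H2O, 0 °C
Reagents that add atoms: dimethyldioxirane, CC1(C)OO1
Why: Rubottom oxidation: soft enolisation goes toward C7 (C9–H is shielded by C10 and the ester), and in the planar C9–C8(OTMS)=C7–C6 array the 9α-angelate blocks the α face, so DMDO epoxidises from the β face and hydrolysis gives the 7β-alcohol (7S).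

Step 8
Reactants: 13 (4S,5S,7S,9S,10R,11R)-9-angeloyloxy-7-hydroxy-15-norlongipin-2-ene-1,8-dione
Product: 14 (4S,5S,7S,8R,9S,10R,11R)-9-angeloyloxy-7,8-dihydroxy-15-norlongipin-2-en-1-one
Conditions: Me4NBH(OAc)3, MeCN/AcOH, −30 °C
Reagents that add atoms: none
Why: Evans–Saksena hydroxyl-directed reduction: the borohydride bound to the 7β-oxygen delivers hydride to C8 on the β face, so the new hydroxyl is α (8R), trans to 7-OH and cis to 9-OAng; the acidic medium suppresses angelate migration and the reagent does not touch the enone.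

Step 9
Reactants: 14 (4S,5S,7S,8R,9S,10R,11R)-9-angeloyloxy-7,8-dihydroxy-15-norlongipin-2-en-1-one
Product: 15 (4S,5S,7S,8R,9S,10R,11R)-8-acetoxy-9-angeloyloxy-7-hydroxy-15-norlongipin-2-en-1-one
Conditions: AcCl (1.1 equiv), 2,4,6-collidine, CH2Cl2, −78 °C
Reagents that add atoms: acetyl chloride, CC(Cl)=O
Why: Sterically controlled O-acylation: the 8-OH is an ordinary secondary alcohol while the 7-OH is neopentyl (next to CMe2), so the acid chloride with a hindered base at low temperature acetylates C8 first, without alkoxide formation and hence without acyl migration.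

Step 10
Reactants: 15 (4S,5S,7S,8R,9S,10R,11R)-8-acetoxy-9-angeloyloxy-7-hydroxy-15-norlongipin-2-en-1-one; 7 angelic acid
Product: 17 (4S,5S,7S,8R,9S,10R,11R)-8-acetoxy-7,9-bis(angeloyloxy)-15-norlongipin-2-en-1-one, via angelic 2,4,6-trichlorobenzoic anhydride 16 (not isolated)
Conditions: 7, 2,4,6-trichlorobenzoyl chloride, Et3N, toluene, rt; then 15, 80 °C
Reagents that add atoms: none
Why: Yamaguchi esterification through the mixed anhydride, run without DMAP, acylates hindered secondary alcohols with angelic acid while keeping the Z geometry; no stereocentre is formed.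

Step 11
Reactants: 17 (4S,5S,7S,8R,9S,10R,11R)-8-acetoxy-7,9-bis(angeloyloxy)-15-norlongipin-2-en-1-one
Product: 19 (3R,4S,5S,7S,8R,9S,10R,11R)-8-acetoxy-7,9-bis(angeloyloxy)longipinan-1-one (target), via lithium enolate 18 (not isolated)
Conditions: Me2CuLi, Et2O, −78 °C; then aq. NH4Cl
Reagents that add atoms: lithium dimethylcuprate, [Li+].C[Cu-]C
Why: Gilman conjugate addition: methyl adds to C3 from the face anti to the C10 bridge, whose C14 methyl overhangs the other face (as with apoverbenone), setting 3R; simple hydrogenation of the corresponding C15-bearing enone would give the C3 epimer, and the α,β-dimethylacrylate esters and the acetate are inert at −78 °C.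

## Compound list

1 | (+)-α-longipinene, (1R,2S,7R,8R)-2,6,6,9-tetramethyltricyclo[5.4.0.0(2,8)]undec-9-ene | C1CC[C@]2(C)[C@@H]3[C@@H]([C@H]2CC=C3C)C1(C)C | starting material
2 | (4R,5S,10R,11R)-longipin-2-en-1-one | C1CC[C@]2(C)[C@@H]3[C@@H]([C@H]2C(=O)C=C3C)C1(C)C | intermediate
3 | (4S,5S,10R,11R)-15-hydroxylongipin-2-en-1-one | C1CC[C@]2(C)[C@@H]3[C@@H]([C@H]2C(=O)C=C3CO)C1(C)C | intermediate (not isolated)
4 | (4S,5S,10R,11R)-1-oxolongipin-2-en-15-al | C1CC[C@]2(C)[C@@H]3[C@@H]([C@H]2C(=O)C=C3C=O)C1(C)C | intermediate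
5 | (4S,5S,10R,11R)-15-norlongipin-2-en-1-one | C1CC[C@]2(C)[C@@H]3[C@@H]([C@H]2C(=O)C=C3)C1(C)C | intermediate
6 | (4S,5S,10R,11R)-15-norlongipin-2-ene-1,8-dione | C1C(=O)C[C@]2(C)[C@@H]3[C@@H]([C@H]2C(=O)C=C3)C1(C)C | intermediate
7 | angelic acid, (Z)-2-methylbut-2-enoic acid | C/C=C(/C)C(=O)O | starting material
8 | peroxyangelic acid | C/C=C(/C)C(=O)OO | intermediate (not isolated)
9 | di(angeloyl) peroxide, bis[(Z)-2-methylbut-2-enoyl] peroxide | C/C=C(/C)C(=O)OOC(=O)/C(C)=C\C | intermediate
10 | (4S,5S,9S,10R,11R)-9-angeloyloxy-15-norlongipin-2-ene-1,8-dione | C1C(=O)[C@@H](OC(=O)/C(C)=C\C)[C@]2(C)[C@@H]3[C@@H]([C@H]2C(=O)C=C3)C1(C)C | intermediate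
11 | TMS enol ether: (9S)-9-angeloyloxy-8-(trimethylsilyloxy)-15-norlongipina-2,7-dien-1-one | C1=C(O[Si](C)(C)C)[C@@H](OC(=O)/C(C)=C\C)[C@]2(C)[C@@H]3[C@@H]([C@H]2C(=O)C=C3)C1(C)C | intermediate (not isolated)
12 | silyloxy epoxide: 9α-angeloyloxy-7β,8β-epoxy-8α-(trimethylsilyloxy)-15-norlongipin-2-en-1-one | O1[C@@H]2[C@@]1(O[Si](C)(C)C)[C@@H](OC(=O)/C(C)=C\C)[C@]3(C)[C@@H]4[C@@H]([C@H]3C(=O)C=C4)C2(C)C | intermediate (not isolated)
13 | (4S,5S,7S,9S,10R,11R)-9-angeloyloxy-7-hydroxy-15-norlongipin-2-ene-1,8-dione | O[C@@H]1C(=O)[C@@H](OC(=O)/C(C)=C\C)[C@]2(C)[C@@H]3[C@@H]([C@H]2C(=O)C=C3)C1(C)C | intermediate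
14 | (4S,5S,7S,8R,9S,10R,11R)-9-angeloyloxy-7,8-dihydroxy-15-norlongipin-2-en-1-one | O[C@@H]1[C@@H](O)[C@@H](OC(=O)/C(C)=C\C)[C@]2(C)[C@@H]3[C@@H]([C@H]2C(=O)C=C3)C1(C)C | intermediate
15 | (4S,5S,7S,8R,9S,10R,11R)-8-acetoxy-9-angeloyloxy-7-hydroxy-15-norlongipin-2-en-1-one | O[C@@H]1[C@@H](OC(C)=O)[C@@H](OC(=O)/C(C)=C\C)[C@]2(C)[C@@H]3[C@@H]([C@H]2C(=O)C=C3)C1(C)C | intermediate
16 | angelic 2,4,6-trichlorobenzoic anhydride | C/C=C(/C)C(=O)OC(=O)c1c(Cl)cc(Cl)cc1Cl | intermediate (not isolated)
17 | (4S,5S,7S,8R,9S,10R,11R)-8-acetoxy-7,9-bis(angeloyloxy)-15-norlongipin-2-en-1-one | C/C=C(/C)C(=O)O[C@@H]1[C@@H](OC(C)=O)[C@@H](OC(=O)/C(C)=C\C)[C@]2(C)[C@@H]3[C@@H]([C@H]2C(=O)C=C3)C1(C)C | intermediate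
18 | lithium enolate of 19 (C1–O−, C1=C2) | C/C=C(/C)C(=O)O[C@@H]1[C@@H](OC(C)=O)[C@@H](OC(=O)/C(C)=C\C)[C@]2(C)[C@@H]3[C@@H]([C@H]2C([O-])=C[C@H]3C)C1(C)C.[Li+] | intermediate (not isolated)
19 | (3R,4S,5S,7S,8R,9S,10R,11R)-8-acetoxy-7,9-bis(angeloyloxy)longipinan-1-one | C/C=C(/C)C(=O)O[C@@H]1[C@@H](OC(C)=O)[C@@H](OC(=O)/C(C)=C\C)[C@]2(C)[C@@H]3[C@@H]([C@H]2C(=O)C[C@H]3C)C1(C)C | target

## Step count and risks

Total step count: 11 (steps 1–11, step 5 being a one-step side branch). Longest linear sequence: 10 (steps 1–4 and 6–11 from (+)-α-longipinene).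

Three steps most likely to fail:

**Step 4 (C8–H ketonisation next to an enone).** The risks are attack at C7/C9 or on the enone. The fallback sets out from 5: an engineered P450-BM3 variant (NADPH recycling with glucose/GDH, air, pH 8 buffer) hydroxylates the same exposed methylene to give (8R)-8-hydroxy-15-norlongipin-2-en-1-one F1 (either C8 epimer serves), and Dess–Martin periodinane then oxidises the alcohol, coming back to the route at 6.

**Step 6 (the proposed new α-angeloyloxylation).** The risks are low enamine reactivity of the hindered ketone, C7/C9 site selectivity, or radical decomposition of the peroxide. The fallback uses known chemistry and sets out from 6. TBSOTf/Et3N gives 8-(tert-butyldimethylsilyloxy)-15-norlongipina-2,8-dien-1-one F2. Shi asymmetric epoxidation (the fructose-derived ketone enantiomer that attacks the α face, Oxone, K2CO3, MeCN/DMM/buffer, 0 °C) gives 8α,9α-epoxy-8β-(tert-butyldimethylsilyloxy)-15-norlongipin-2-en-1-one F3. This is opened in the same pot with TBAF/AcOH to (9S)-9-hydroxy-15-norlongipin-2-ene-1,8-dione F4. Yamaguchi esterification of F4 with 7 comes back to the route at 10.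

**Step 10 (angeloylation of the neopentyl 7-OH).** The risks are sluggish acylation, Z→E isomerisation to the tiglate, or acetyl migration from O8. The fallback sets out from 15 and builds the angelate double bond on the ester instead. DCC/DMAP esterification with 2-[bis(2,2,2-trifluoroethoxy)phosphoryl]propanoic acid gives 8-acetoxy-9-angeloyloxy-7-{2-[bis(2,2,2-trifluoroethoxy)phosphoryl]propanoyloxy}-15-norlongipin-2-en-1-one F5 (epimeric at the phosphonate α-carbon). Still–Gennari olefination (KHMDS, 18-crown-6, acetaldehyde, THF, −78 °C) then forms the (Z)-2-methylbut-2-enoate and comes back to the route at 17.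

## Further compounds

F1 | step 4 | (8R)-8-hydroxy-15-norlongipin-2-en-1-one | C1[C@@H](O)C[C@]2(C)[C@@H]3[C@@H]([C@H]2C(=O)C=C3)C1(C)C
F2 | step 6 | 8-(tert-butyldimethylsilyloxy)-15-norlongipina-2,8-dien-1-one | C1C(O[Si](C)(C)C(C)(C)C)=C[C@]2(C)[C@@H]3[C@@H]([C@H]2C(=O)C=C3)C1(C)C
F3 | step 6 | 8α,9α-epoxy-8β-(tert-butyldimethylsilyloxy)-15-norlongipin-2-en-1-one | C1[C@@]2(O[Si](C)(C)C(C)(C)C)O[C@H]2[C@]3(C)[C@@H]4[C@@H]([C@H]3C(=O)C=C4)C1(C)C
F4 | step 6 | (9S)-9-hydroxy-15-norlongipin-2-ene-1,8-dione | C1C(=O)[C@@H](O)[C@]2(C)[C@@H]3[C@@H]([C@H]2C(=O)C=C3)C1(C)C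
F5 | step 10 | 8-acetoxy-9-angeloyloxy-7-{2-[bis(2,2,2-trifluoroethoxy)phosphoryl]propanoyloxy}-15-norlongipin-2-en-1-one | CC(P(=O)(OCC(F)(F)F)OCC(F)(F)F)C(=O)O[C@@H]1[C@@H](OC(C)=O)[C@@H](OC(=O)/C(C)=C\C)[C@]2(C)[C@@H]3[C@@H]([C@H]2C(=O)C=C3)C1(C)C
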